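Percent of the starting complex charged is the unit of your two runs, and in that unit the end of this flask can be reckoned before it is reached.

| setting | Tuesday's | Saturday's | red | amber | blue |
|---|---|---|---|---|---|
| starting complex | 0.096 M | 0.096 M | 0.096 M | 0.096 M | 0.096 M |
| incoming ligand | 3 equiv | 3 equiv | 3.00 equiv | 3.00 equiv | 3.00 equiv |
| leaving ligand | 1.1 equiv | 3 equiv | 1.00 equiv | 1.50 equiv | 2.50 equiv |
| protic impurity | 4.8 mM | 4.8 mM | 4.80 mM | 4.80 mM | 4.80 mM |
| remark | run made earlier | run made earlier |  |  |  |
| time |  |  | 5.0 d | 5.0 d | 5.0 d |

| run | time / d | complex with two exchanged / % | starting complex / % |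
|---|---|---|---|
| Tuesday's | 0.250 | 10.7 | 60.3 |
| Tuesday's | 0.417 | 21.2 | 45.1 |
| Tuesday's | 0.625 | 32.3 | 33.3 |
| Tuesday's | 1.04 | 48.3 | 19.0 |
| Tuesday's | 1.67 | 60.0 | 10.2 |
| Tuesday's | 2.50 | 66.2 | 5.5 |
| Tuesday's | 4.00 | 67.9 | 2.8 |
| Saturday's | 0.250 | 10.7 | 60.7 |
| Saturday's | 0.417 | 19.9 | 45.1 |
| Saturday's | 0.625 | 29.9 | 33.5 |
| Saturday's | 1.04 | 43.7 | 19.9 |
| Saturday's | 1.67 | 52.6 | 10.9 |
| Saturday's | 2.50 | 56.6 | 6.3 |
| Saturday's | 4.00 | 58.5 | 4.0 |

(readings scatter by 0.3 percentage points)

- what was read earlier has a scatter of 0.3 percentage points, one standard deviation
- "hardly changes" means that all values lie within two and a half points (for a concentration: within two and a half percent of the largest)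

1. [complex with two exchanged] at the end for red, amber, blue, in this order
2. the course of these numbers from the first flask to the last (rises, then falls / falls all the way / hardly changes / rises all the way / falls, then rises)

Between 2.50 d and 4.00 d the complex with two exchanged gains 1.7 percentage points in Tuesday's run and 1.9 points in Saturday's, so you may treat the last readings as close to the end. Yet Saturday's run, with more leaving ligand, stands 9.4 points lower than Tuesday's, which points to a reversible second exchange.

Count what the two columns leave out as complex with one exchanged: 29.3 % on Tuesday and 37.5 % on Saturday. Each exchange takes one incoming ligand and frees one leaving ligand, and you set the protic impurity aside. Then form the exchange quotient: complex with two exchanged times leaving ligand, divided by complex with one exchanged times incoming ligand. At the end of the second step this quotient is an estimate of its equilibrium constant, read from scattered readings with the protic impurity set aside. It reads 4.73 on Tuesday and 4.87 on Saturday, so carry their mean, 4.80.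

Hold it fixed, solve the balance with the starting complex left as in the nearest run, and you get 0.0660 M for red and 0.0580 M for blue.

The forecast gives 0.0663 M, 0.0634 M and 0.0585 M, course: falls all the way. Its ground is “the second step is a reversible equilibrium”. Its red and blue values stand slightly above yours.

The flasks give 0.0665 M, 0.0636 M and 0.0585 M, course: falls all the way. A one-step fit, first order each way, with all reacted starting complex read as complex with two exchanged, answers hardly changes, so flasks behaving like that fit would prove the forecast wrong.

    starting complex + incoming ligand ⇌ leaving ligand + complex with one exchanged (K = 31.0, k = 0.330 M⁻¹ h⁻¹)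
    complex with one exchanged + incoming ligand ⇌ leaving ligand + complex with two exchanged (K = 5.10, k = 0.390 M⁻¹ h⁻¹)
    protic impurity + incoming ligand → quenched reagent (k = 9.20 M⁻¹ h⁻¹)

Red's end amounts give a quotient of 5.07, against the 4.80 carried. In blue, 45.9 % of the incoming ligand's charge and 163 % of the leaving ligand's charge remain at the end, so 4.80 asks for 1.62 complex with two exchanged per complex with one exchanged, and blue holds 1.72.

(The runs come from a simulation for substances that don't exist; the scatter is artificial.)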